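**Proposed synthesis of artopetelin C: ring A closed last by an intramolecular Claisen condensation on a furan**

## Analysis of the target

Artopetelin C is a 2-arylbenzofuran. Ring A (C3a, C4, C5, C6, C7, C7a) is a resorcinol with hydroxyls on C4 and C6 and a 2-methylbut-3-en-2-yl (1,1-dimethylallyl) group on C7, next to the furan oxygen O1. Ring B (C1'–C6') is a pentasubstituted benzene: C1' is bonded to furan C2, C2' carries a 3-methylbut-2-enyl (prenyl) group, C3' a hydroxyl, C4' a hydrogen, and C5'–O with C6'–CH2 is fused into a 2,2-dimethylchroman. The molecule has no stereocentre, and the C2–C1' axis has only O1 and C3–H on the furan side, so nothing stereochemical has to be controlled. The sensitive groups are three electron-rich phenols (oxidation), a prenyl group and a 1,1-dimethylallyl group each ortho to a phenol (acid-induced cyclisation), and a terminal vinyl group; strong acid, electrophilic halogen and hydrogenation are therefore excluded late in the route. Three things make the synthesis hard. The quaternary carbon on C7 sits between O1 and the C6 hydroxyl, where any aromatic substitution or aryl-ether rearrangement would have to choose between C5 and C7. The C2–C1' bond joins a carbon with two ortho substituents. And C1' is meta to both ring B oxygens, so phenol-directed chemistry cannot reach it. The route rests on the 1,3-relationship of the C4 and C6 oxygens in a ring fused to the furan through C3a–C7a. Read backwards, C4 is an ester carbonyl on furan C3, C6 is a ketone carbonyl, C5 is the methyl group of that ketone, and C7 is an sp3 carbon on furan C2 that can receive its quaternary substituent before ring A exists.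

## Retrosynthetic reasoning

Compounds are numbered as in the steps below.

**27 to 26.** The last bond cut is O3'–Si. Ring B carries one silyl ether from its first differentiation to the end; the two ring A phenols are never protected because they only appear in the step before.

**26 to 24 (through 25).** The C4–C5 bond is cut. Ring A then unfolds to the cyclic 1,3-diketone 25 and further to keto ester 24, in which a methyl ketone and a furan-3-carboxylate face each other across furan C2–C3. This cut is preferred over C5–C6 because the nucleophile is then an unhindered methyl enolate and the electrophile an ester on the ring; the reverse pairing would ask a ring acetyl enolate to attack a carbonyl next to the neopentyl-like C7. The forward reaction has to make one C–C bond and one ring; the aromatisation that follows delivers both phenols free and fixes the C7 substituent between O1 and C6–OH by connectivity alone.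

**24 to 22 (through 23).** The C6–CH3 bond is cut, leading back to carboxylic acid 22. The forward step must deliver one methyl group to an activated acyl carbon (acid chloride 23) without touching the furan ester.

**22 to 19 (through 20 and 21), then 19 to 17 and 18, and 17 to 16.** The bond between the future C7 and the quaternary carbon is cut as a [3,3] shift of the ketene acetal 20 of prenyl ester 19. On an sp3 carbon the allyl group can only arrive inverted, as the 1,1-dimethylallyl group, and only on that carbon. Ester 19 comes from acid 17 and alcohol 18; acid 17 comes from diester 16 by hydrolysis of the aliphatic ester, which is far more reactive than the conjugated, flanked furan-3-carboxylate.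

**16 to 5 and 15.** The C2–C1' bond (furan C5 to ring B) is cut as a biaryl coupling between furyl boronate 5 and aryl triflate 15. The hindrance lies entirely on ring B, so the smallest possible partner is put on the other side. Letting the halocarbonyl component of a Feist–Benary reaction carry ring B was considered and dropped: the carbonyl carbon of that component becomes furan C4, so ring B would end up on the wrong carbon. The alkylation and acid cyclodehydration variant gives the right isomer but exposes the prenyl group to acid; it is kept as a reserve.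

**5 to 4, and 4 to 1 and 2 (through 3).** The boronate is made from the C5–H bond of furan 4. Furan 4 is cut across O1–C5 and C3–C4 into ketodiester 1 and aldehyde 2. With this aldehyde the Feist–Benary regiochemistry is exactly what is needed: the two esters at C2–CH2 and C3, and C5 unsubstituted.

**15 to 14, 14 to 12 (through 13), and 12 to 10 and 11.** The triflate carbon is a former phenol carbon, so ring B can be drawn from a threefold oxygenated benzene, which answers the problem that C1' is meta to both remaining oxygens. The prenyl group on chroman C6 is cut back to a 1,1-dimethylallyl ether on O5 (12). Its aromatic Claisen shift can only go to C6, since the other ortho carbon is the ring fusion, and it releases O5–H for triflation. One sequence thus places the prenyl group and tells the two oxygens apart.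

**10 to 9, 9 to 6 and 7 (through 8), and 11 to 7.** Silyl ether 10 comes from diol 9 by silylation of the less hindered O7. Chroman 9 is cut at C4a–C4 and O1–C2 into symmetric triol 6 and alcohol 7, a disconnection with no regiochemical choice. Carbonate 11 derives from the same alcohol 7.

## Alternatives that were turned down

**Alternative 1: double aromatic Claisen on ring B.**
- Disconnection and key step: both benzylic bonds of ring B (C2'–CH2 and C6'–CH2) are cut back to two 1,1-dimethylallyl ethers on a symmetric ring B benzoate, A1, whose ester blocks C4'. Heating A1 would shift both allyl groups to the only free ortho carbons and give the bis-prenyl salicylate A2.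
- For it: the step needs no reagent, its regiochemistry is locked by the blocking ester, and the biaryl bond is made before the flanking groups exist. On that last point it is stronger than the chosen route, which has to couple at a doubly ortho-substituted carbon.
- Against it: A2 is symmetric about the C1'–C4' axis. Exactly one of two identical prenyl groups must then close onto its neighbouring phenol, an acid-mediated and statistical operation carried out while ring A holds a 1,1-dimethylallyl group beside a silyl ether. The blocking ester must afterwards be hydrolysed and decarboxylated from a doubly flanked, hydrogen-bonded position. The ring A half with its C7 quaternary carbon is simply presupposed.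
- Comparison: the chosen route is longer and more linear, but it builds the chroman before the prenyl group exists, has no desymmetrisation, and solves the C7 problem by construction.

**Alternative 2: oxidative C–H cyclisation of an aryloxyacrylate.**
- Disconnection and key step: the furan is cut at C3a–C3. The aryloxyacrylate A3 would be cyclised under oxidative palladium catalysis (divalent palladium regenerated by a silver oxidant) through palladation of the one free ortho C–H of the aryloxy ring, giving the benzofuran-3-carboxylate A4.
- For it: the route is convergent, the site of C–H activation is unambiguous, and the step count on paper is low. In convergence it is stronger than the chosen route.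
- Against it: electrophilic divalent palladium and a silver oxidant at high temperature meet three alkenes, one of them a terminal vinyl group, so Wacker-type oxidation, allylic C–H activation and Heck insertion all compete. A3 itself requires adding a hindered phenol to a propiolate bearing the doubly ortho-substituted ring B. A4 carries a C3 ester that the target lacks, and removing it from between ring B and the C4 silyl ether needs forcing hydrolysis and decarboxylation. The phenol component again needs the 1,1-dimethylallyl group placed between two oxygens, which is the unsolved ring A problem.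
- Comparison: the chosen route spends more steps but uses only acid–base, pericyclic and one cross-coupling step on the alkene-bearing intermediates, and ends with a single deprotection.

**Alternative 3: Diels–Alder construction of ring B.**
- Disconnection and key step: ring B is cut at C1'–C2' and C5'–C6'. The 4-substituted bis(silyloxy)diene A5 and the benzofuranyl ynone A6 would combine in a [4+2] cycloaddition, and loss of the methoxy and silyl groups would aromatise the adduct to resorcinol A7, which carries a 3-methylbut-2-enoyl group on C6'.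
- For it: no substitution or cross-coupling on ring B is needed, the polarity of the two partners fixes the regiochemistry, and the acyl group is placed for an oxa-Michael closure of the pyran ring. In avoiding the hindered biaryl coupling it is stronger than the chosen route.
- Against it: the new C1'–C2' bond joins a substituted diene terminus to the alkyne carbon that bears the whole benzofuran, a congested cycloaddition with the enone of A6 as a competing acceptor. After A7 the route still needs ring closure to a chromanone and removal of its carbonyl in the presence of two acid- and reduction-sensitive alkenes. The ring A benzofuran with its quaternary C7 substituent must again be made first by other means.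
- Comparison: the chosen route has the saturated chroman from its third step, no late deoxygenation, and one step after the key step.

Key step: step 14

## Route

Abbreviation: ArB = 2,2-dimethyl-6-(3-methylbut-2-enyl)-7-(triisopropylsilyloxy)chroman-5-yl, that is ring B with its chroman ring, attached through C1'.

Assumption: the C2–C1' aryl–furyl axis is taken to rotate freely at room temperature; the stereocentres of 3, 13 and 21–25 are formed racemic and are all erased later in the route.

Step 1
Reactants: 1 dimethyl 3-oxopentanedioate; 2 chloroacetaldehyde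
Product: 4 methyl 2-(2-methoxy-2-oxoethyl)furan-3-carboxylate, via dihydrofuranol 3 (not isolated)
Conditions: ClCH2CHO (50% aq.), pyridine, rt → 50 °C
Reagents that add atoms: none
Why: Feist–Benary furan synthesis: the enolised C2 of 1 adds to the aldehyde of 2, the enol oxygen displaces chloride to close 3, and loss of water aromatises; the aldehyde carbon becomes C4 and the CH2Cl carbon C5, so C5–H stays free and the two esters sit on C2–CH2 and C3.

Step 2
Reactants: 4 methyl 2-(2-methoxy-2-oxoethyl)furan-3-carboxylate
Product: 5 methyl 2-(2-methoxy-2-oxoethyl)-5-(4,4,5,5-tetramethyl-1,3,2-dioxaborolan-2-yl)furan-3-carboxylate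
Conditions: [Ir(OMe)(cod)]2 (1.5 mol %), 4,4'-di-tert-butyl-2,2'-bipyridine (3 mol %), B2pin2 (1.0 equiv), THF, rt → 50 °C
Reagents that add atoms: bis(pinacolato)diboron, CC1(C)OB(OC1(C)C)B1OC(C)(C)C(C)(C)O1
Why: Iridium-catalysed aromatic C–H borylation; furans react at the α-position, C5–H is the only α C–H and is unhindered, whereas C4–H is β and flanked by the ester; esters and the activated CH2 tolerate these neutral conditions.

Step 3
Reactants: 6 phloroglucinol; 7 2-methylbut-3-en-2-ol
Product: 9 2,2-dimethylchroman-5,7-diol, via C-prenyl triol 8 (not isolated)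
Conditions: Amberlyst 15, THF, 65 °C (6 in twofold excess)
Reagents that add atoms: none
Why: Acid-catalysed Friedel–Crafts prenylation of the symmetric triol (all ring positions equivalent) gives 8, whose alkene is protonated to the tertiary cation and captured by an ortho hydroxyl (Markovnikov hydroalkoxylation) to close the chroman; the excess of 6 holds back a second annulation.

Step 4
Reactants: 9 2,2-dimethylchroman-5,7-diol
Product: 10 2,2-dimethyl-7-(triisopropylsilyloxy)chroman-5-ol
Conditions: iPr3SiCl (1.0 equiv), imidazole, DMF, −20 → 0 °C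
Reagents that add atoms: chlorotriisopropylsilane, CC(C)[Si](Cl)(C(C)C)C(C)C
Why: Silyl ether formation under steric control: O7 has two ortho hydrogens whereas O5 lies beside the ring CH2 on C4, so one equivalent of the bulky chlorosilane should go mainly to O7; the triisopropylsilyl ether also withstands the hydroxide, phosphate and methoxide met later.

Step 5
Reactants: 7 2-methylbut-3-en-2-ol
Product: 11 tert-butyl 2-methylbut-3-en-2-yl carbonate
Conditions: n-BuLi, THF, −78 °C; Boc2O, → rt; aq. NH4Cl
Reagents that add atoms: di-tert-butyl dicarbonate, CC(C)(C)OC(=O)OC(=O)OC(C)(C)C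
Why: Acylation of the lithium alkoxide of a tertiary alcohol by the dicarbonate, a standard preparation of mixed tert-allyl carbonates.

Step 6
Reactants: 10 2,2-dimethyl-7-(triisopropylsilyloxy)chroman-5-ol; 11 tert-butyl 2-methylbut-3-en-2-yl carbonate
Product: 12 2,2-dimethyl-5-(2-methylbut-3-en-2-yloxy)-7-(triisopropylsilyloxy)chroman
Conditions: Pd(PPh3)4 (3 mol %), THF, 0 °C
Reagents that add atoms: none
Why: Tsuji–Trost O-allylation: zerovalent palladium ionises 11 to a 1,1-dimethyl-π-allyl complex with loss of CO2, the tert-butoxide set free deprotonates the phenol, and the phenoxide attacks the more substituted allyl terminus under kinetic control at low temperature to give the tertiary ether.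

Step 7
Reactants: 12 2,2-dimethyl-5-(2-methylbut-3-en-2-yloxy)-7-(triisopropylsilyloxy)chroman
Product: 14 2,2-dimethyl-6-(3-methylbut-2-enyl)-7-(triisopropylsilyloxy)chroman-5-ol, via cyclohexadienone 13 (not isolated)
Conditions: PhMe, 110 °C
Reagents that add atoms: none
Why: Aromatic Claisen rearrangement: the [3,3] shift can only go to C6, the single unsubstituted ortho carbon of O5 (the other is the ring fusion C4a), and inverts the allyl unit so that the C-bound group is the 3-methylbut-2-enyl group; dienone 13 tautomerises to the phenol and frees O5–H.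

Step 8
Reactants: 14 2,2-dimethyl-6-(3-methylbut-2-enyl)-7-(triisopropylsilyloxy)chroman-5-ol
Product: 15 2,2-dimethyl-6-(3-methylbut-2-enyl)-7-(triisopropylsilyloxy)chroman-5-yl trifluoromethanesulfonate
Conditions: Tf2O, pyridine, CH2Cl2, −78 → 0 °C
Reagents that add atoms: trifluoromethanesulfonic anhydride, O=S(=O)(OS(=O)(=O)C(F)(F)F)C(F)(F)F
Why: Sulfonylation of a hindered phenol; excess pyridine keeps the medium from turning acidic, so the prenyl group beside the phenol does not cyclise.

Step 9
Reactants: 15 2,2-dimethyl-6-(3-methylbut-2-enyl)-7-(triisopropylsilyloxy)chroman-5-yl trifluoromethanesulfonate; 5 methyl 2-(2-methoxy-2-oxoethyl)-5-(4,4,5,5-tetramethyl-1,3,2-dioxaborolan-2-yl)furan-3-carboxylate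
Product: 16 methyl 5-ArB-2-(2-methoxy-2-oxoethyl)furan-3-carboxylate
Conditions: Pd(OAc)2 (5 mol %), SPhos (10 mol %), K3PO4, PhMe/H2O (10:1), 80 °C
Reagents that add atoms: none
Why: Suzuki–Miyaura coupling: the bulky, electron-rich biarylphosphine supports oxidative addition into the doubly ortho-substituted triflate (its carbon is meta to both ring oxygens and so not deactivated) and reductive elimination, while the furyl boronate is a small partner flanked only by O1 and C4–H.

Step 10
Reactants: 16 methyl 5-ArB-2-(2-methoxy-2-oxoethyl)furan-3-carboxylate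
Product: 17 2-[5-ArB-3-(methoxycarbonyl)furan-2-yl]acetic acid
Conditions: LiOH·H2O (1.1 equiv), THF/MeOH/H2O, 0 °C; then dil. HCl to pH 4, 0 °C
Reagents that add atoms: lithium hydroxide (aqueous), [Li+].[OH-]
Why: Chemoselective saponification: the unhindered aliphatic ester is hydrolysed far faster than the furan-3-carboxylate, which is conjugated to the electron-rich ring and shielded on both sides; the triisopropylsilyl aryl ether survives cold hydroxide.

Step 11
Reactants: 17 2-[5-ArB-3-(methoxycarbonyl)furan-2-yl]acetic acid; 18 3-methylbut-2-en-1-ol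
Product: 19 methyl 5-ArB-2-[2-(3-methylbut-2-enyloxy)-2-oxoethyl]furan-3-carboxylate
Conditions: EDC·HCl, DMAP (cat.), CH2Cl2, 0 °C → rt
Reagents that add atoms: none
Why: Steglich-type carbodiimide esterification of an unhindered acid with a primary allylic alcohol under neutral conditions.

Step 12
Reactants: 19 methyl 5-ArB-2-[2-(3-methylbut-2-enyloxy)-2-oxoethyl]furan-3-carboxylate
Product: 22 2-[5-ArB-3-(methoxycarbonyl)furan-2-yl]-3,3-dimethylpent-4-enoic acid (racemic), via silyl ketene acetal 20 (not isolated), via trimethylsilyl ester 21 (not isolated)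
Conditions: LiN(iPr)2 (1.2 equiv), THF, −78 °C; Me3SiCl, −78 °C → rt, then 60 °C; pH 4 buffer
Reagents that add atoms: none
Why: Ireland–Claisen rearrangement: O-silylation of the lithium enolate gives 20, whose [3,3] shift joins the α-carbon to the dimethyl-substituted allyl terminus with allyl inversion, so the 1,1-dimethylallyl group lands on the future C7 with no regiochemical alternative; the new stereocentre is racemic and is erased in step 14.

Step 13
Reactants: 22 2-[5-ArB-3-(methoxycarbonyl)furan-2-yl]-3,3-dimethylpent-4-enoic acid
Product: 24 methyl 5-ArB-2-(4,4-dimethyl-2-oxohex-5-en-3-yl)furan-3-carboxylate (racemic), via acid chloride 23 (not isolated)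
Conditions: 1-chloro-N,N,2-trimethylprop-1-en-1-amine, CH2Cl2, 0 °C → rt; then Me2CuLi (from MeLi and CuI), Et2O, −78 °C; aq. NH4Cl
Reagents that add atoms: lithium dimethylcuprate, [Li+].C[Cu-]C (made in the flask from methyllithium, [Li]C, and CuI, [Cu]I)
Why: The α-chloroenamine converts the acid into 23 without releasing HCl, so the alkenes are safe; acylation of the Gilman cuprate (monovalent copper) then takes the acid chloride to the methyl ketone and stops there, since neither the furan ester nor the product ketone reacts with the cuprate at −78 °C.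

Step 14
Reactants: 24 methyl 5-ArB-2-(4,4-dimethyl-2-oxohex-5-en-3-yl)furan-3-carboxylate
Product: 26 2-ArB-7-(2-methylbut-3-en-2-yl)benzofuran-4,6-diol (3'-O-triisopropylsilyl artopetelin C), via cyclic diketone 25 (not isolated)
Conditions: LiN(SiMe3)2 (4 equiv), THF, −78 °C → rt; aq. NH4Cl (pH 6)
Reagents that add atoms: none
Why: Intramolecular Claisen (Dieckmann-type) condensation followed by aromatisation. With excess base the acetyl CH3 is deprotonated (after or beside the more acidic methine), and the methyl enolate carbon adds to the ester carbonyl on furan C3; the tetrahedral intermediate expels methoxide to give diketone 25 with the new C4–C5 bond. Ring A closes in a 6-exo-trig mode (enolate carbon onto an exocyclic C=O). Diketone 25 is at once deprotonated at C5 and C7 and tautomerises to the aromatic 4,6-diolate, an irreversible sink that consumes two equivalents of base and pulls all enolate equilibria forward. The closest known reaction is the base-mediated cyclisation of ortho-(2-oxoalkyl) aryl esters to 1,3-naphthalenediols. No stereocentre is formed, and the racemic methine becomes the sp2 carbon C7. The selectivity needed is C-acylation by the methyl carbon: the methine carbon could only close a four-membered ring, and O-acylation by the internal enolate, which would close a six-membered enol lactone, is reversible in the presence of the methoxide set free, whereas the C–C path ends in the aromatic dianion. The triisopropylsilyl ether resists that methoxide, and the prenyl, vinyl and chroman units are inert to amide base; the mildly acidic quench avoids cyclisation of the 1,1-dimethylallyl group onto the new C6 hydroxyl.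

Step 15
Reactants: 26 2-ArB-7-(2-methylbut-3-en-2-yl)benzofuran-4,6-diol
Product: 27 artopetelin C
Conditions: Bu4NF (1.2 equiv), AcOH (1.2 equiv), THF, 0 °C, under argon
Reagents that add atoms: none
Why: Fluoride cleavage of the aryl silyl ether; the acetic acid buffer keeps the triphenol from standing as an air-sensitive phenoxide and no acid strong enough to cyclise either allyl group is present.

## Compound list

1 | dimethyl 3-oxopentanedioate | COC(=O)CC(=O)CC(=O)OC | starting material
2 | chloroacetaldehyde | O=CCCl | starting material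
3 | methyl 4-hydroxy-2-(2-methoxy-2-oxoethyl)-4,5-dihydrofuran-3-carboxylate (racemic) | COC(=O)CC1=C(C(=O)OC)C(O)CO1 | intermediate
4 | methyl 2-(2-methoxy-2-oxoethyl)furan-3-carboxylate | COC(=O)Cc1occc1C(=O)OC | intermediate
5 | methyl 2-(2-methoxy-2-oxoethyl)-5-(4,4,5,5-tetramethyl-1,3,2-dioxaborolan-2-yl)furan-3-carboxylate | COC(=O)Cc1oc(B2OC(C)(C)C(C)(C)O2)cc1C(=O)OC | intermediate
6 | phloroglucinol (benzene-1,3,5-triol) | Oc1cc(O)cc(O)c1 | starting material
7 | 2-methylbut-3-en-2-ol | C=CC(C)(C)O | starting material
8 | 2-(3-methylbut-2-enyl)benzene-1,3,5-triol | CC(C)=CCc1c(O)cc(O)cc1O | intermediate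
9 | 2,2-dimethylchroman-5,7-diol | CC1(C)CCc2c(O)cc(O)cc2O1 | intermediate
10 | 2,2-dimethyl-7-(triisopropylsilyloxy)chroman-5-ol | CC1(C)CCc2c(O)cc(O[Si](C(C)C)(C(C)C)C(C)C)cc2O1 | intermediate
11 | tert-butyl 2-methylbut-3-en-2-yl carbonate | C=CC(C)(C)OC(=O)OC(C)(C)C | intermediate
12 | 2,2-dimethyl-5-(2-methylbut-3-en-2-yloxy)-7-(triisopropylsilyloxy)chroman | C=CC(C)(C)Oc1cc(O[Si](C(C)C)(C(C)C)C(C)C)cc2c1CCC(C)(C)O2 | intermediate
13 | 2,2-dimethyl-6-(3-methylbut-2-enyl)-7-(triisopropylsilyloxy)-3,4-dihydro-2H-chromen-5(6H)-one (racemic) | CC1(C)CCC2=C(O1)C=C(O[Si](C(C)C)(C(C)C)C(C)C)C(CC=C(C)C)C2=O | intermediate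
14 | 2,2-dimethyl-6-(3-methylbut-2-enyl)-7-(triisopropylsilyloxy)chroman-5-ol | CC1(C)CCc2c(O)c(CC=C(C)C)c(O[Si](C(C)C)(C(C)C)C(C)C)cc2O1 | intermediate
15 | 2,2-dimethyl-6-(3-methylbut-2-enyl)-7-(triisopropylsilyloxy)chroman-5-yl trifluoromethanesulfonate | CC1(C)CCc2c(OS(=O)(=O)C(F)(F)F)c(CC=C(C)C)c(O[Si](C(C)C)(C(C)C)C(C)C)cc2O1 | intermediate
16 | methyl 5-ArB-2-(2-methoxy-2-oxoethyl)furan-3-carboxylate | COC(=O)Cc1oc(-c2c(CC=C(C)C)c(O[Si](C(C)C)(C(C)C)C(C)C)cc3c2CCC(C)(C)O3)cc1C(=O)OC | intermediate
17 | 2-[5-ArB-3-(methoxycarbonyl)furan-2-yl]acetic acid | OC(=O)Cc1oc(-c2c(CC=C(C)C)c(O[Si](C(C)C)(C(C)C)C(C)C)cc3c2CCC(C)(C)O3)cc1C(=O)OC | intermediate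
18 | 3-methylbut-2-en-1-ol | CC(C)=CCO | starting material
19 | methyl 5-ArB-2-[2-(3-methylbut-2-enyloxy)-2-oxoethyl]furan-3-carboxylate | CC(C)=CCOC(=O)Cc1oc(-c2c(CC=C(C)C)c(O[Si](C(C)C)(C(C)C)C(C)C)cc3c2CCC(C)(C)O3)cc1C(=O)OC | intermediate
20 | methyl 5-ArB-2-[2-(3-methylbut-2-enyloxy)-2-(trimethylsilyloxy)ethenyl]furan-3-carboxylate (silyl ketene acetal, either geometry) | CC(C)=CCOC(O[Si](C)(C)C)=Cc1oc(-c2c(CC=C(C)C)c(O[Si](C(C)C)(C(C)C)C(C)C)cc3c2CCC(C)(C)O3)cc1C(=O)OC | intermediate
21 | trimethylsilyl 2-[5-ArB-3-(methoxycarbonyl)furan-2-yl]-3,3-dimethylpent-4-enoate (racemic) | C=CC(C)(C)C(C(=O)O[Si](C)(C)C)c1oc(-c2c(CC=C(C)C)c(O[Si](C(C)C)(C(C)C)C(C)C)cc3c2CCC(C)(C)O3)cc1C(=O)OC | intermediate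
22 | 2-[5-ArB-3-(methoxycarbonyl)furan-2-yl]-3,3-dimethylpent-4-enoic acid (racemic) | C=CC(C)(C)C(C(=O)O)c1oc(-c2c(CC=C(C)C)c(O[Si](C(C)C)(C(C)C)C(C)C)cc3c2CCC(C)(C)O3)cc1C(=O)OC | intermediate
23 | 2-[5-ArB-3-(methoxycarbonyl)furan-2-yl]-3,3-dimethylpent-4-enoyl chloride (racemic) | C=CC(C)(C)C(C(=O)Cl)c1oc(-c2c(CC=C(C)C)c(O[Si](C(C)C)(C(C)C)C(C)C)cc3c2CCC(C)(C)O3)cc1C(=O)OC | intermediate
24 | methyl 5-ArB-2-(4,4-dimethyl-2-oxohex-5-en-3-yl)furan-3-carboxylate (racemic) | C=CC(C)(C)C(C(C)=O)c1oc(-c2c(CC=C(C)C)c(O[Si](C(C)C)(C(C)C)C(C)C)cc3c2CCC(C)(C)O3)cc1C(=O)OC | intermediate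
25 | 2-ArB-7-(2-methylbut-3-en-2-yl)benzofuran-4,6(5H,7H)-dione (racemic) | C=CC(C)(C)C1C(=O)CC(=O)c2cc(-c3c(CC=C(C)C)c(O[Si](C(C)C)(C(C)C)C(C)C)cc4c3CCC(C)(C)O4)oc12 | intermediate
26 | 2-ArB-7-(2-methylbut-3-en-2-yl)benzofuran-4,6-diol (3'-O-triisopropylsilyl artopetelin C) | C=CC(C)(C)c1c(O)cc(O)c2cc(-c3c(CC=C(C)C)c(O[Si](C(C)C)(C(C)C)C(C)C)cc4c3CCC(C)(C)O4)oc12 | intermediate
27 | artopetelin C | C=CC(C)(C)c1c(O)cc(O)c2cc(-c3c(CC=C(C)C)c(O)cc4c3CCC(C)(C)O4)oc12 | target

## Step count and least certain steps

Total: 15 steps. Longest linear sequence: 12 steps (from 6 to 27 through steps 3, 4 and 6–15); steps 1, 2 and 5 are side branches.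

**Step 14 (key step).** The base removes the more acidic methine proton first. The delocalised enolate so formed may acylate on oxygen, or the second deprotonation at the methyl group may be slow beside the quaternary carbon, so that the sequence stalls before the C–C bond forms. The fallback makes the nucleophilic carbon doubly activated. It sets out from acid chloride 23, made from 22 as in step 13. Acylation of the magnesium enolate of allyl hydrogen malonate (MgCl2, Et3N, MeCN) with loss of CO2 would give allyl 4-[5-ArB-3-(methoxycarbonyl)furan-2-yl]-5,5-dimethyl-3-oxohept-6-enoate F1. Its C2 methylene is deprotonated by NaH in THF and should close onto the furan ester to allyl 2-ArB-4,6-dihydroxy-7-(2-methylbut-3-en-2-yl)benzofuran-5-carboxylate F2. Pd(PPh3)4 with morpholine removes the allyl group to give 2-ArB-4,6-dihydroxy-7-(2-methylbut-3-en-2-yl)benzofuran-5-carboxylic acid F3, a 2,6-dihydroxybenzoic acid that loses CO2 on gentle warming. The fallback comes back to the route at 26.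

**Step 9.** Transmetalation at the congested arylpalladium may be slow enough for protodeboronation of the furyl boronate and hydrolysis of the triflate by aqueous base to win. The fallback builds the furan on ring B under base-free coupling conditions. It sets out from triflate 15. Stille coupling with tributyl(1-ethoxyvinyl)stannane (Pd(PPh3)4, LiCl, dioxane, 100 °C) would give 5-(1-ethoxyvinyl)-2,2-dimethyl-6-(3-methylbut-2-enyl)-7-(triisopropylsilyloxy)chroman F7. N-Bromosuccinimide in aqueous THF at 0 °C reacts at the enol ether, the most nucleophilic alkene, to give 2-bromo-1-ArB-ethanone F8. The sodium enolate of 1 (NaH, THF) is alkylated on its central carbon to dimethyl 2-(2-ArB-2-oxoethyl)-3-oxopentanedioate F9. Cyclodehydration with pyridinium p-toluenesulfonate in toluene at 80 °C, mild enough for the prenyl group, returns to the route at 16; steps 1 and 2 are then not needed.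

**Step 4.** Steric discrimination between O7 and O5 may be incomplete, with silylation spreading over both oxygens. The fallback replaces steric control by chelation. It sets out from 6. Acylation and ring closure with 3-methylbut-2-enoic acid in MeSO3H/P2O5 at 70 °C gives 5,7-dihydroxy-2,2-dimethylchroman-4-one F4. Its O5–H is locked in a hydrogen bond to the C4 carbonyl, so iPr3SiCl and imidazole silylate only O7 to 5-hydroxy-2,2-dimethyl-7-(triisopropylsilyloxy)chroman-4-one F5. Ethyl chloroformate and Et3N give ethyl 2,2-dimethyl-4-oxo-7-(triisopropylsilyloxy)chroman-5-yl carbonate F6. NaBH4 in aqueous THF reduces the ketone, the carbonate migrates to the benzylic oxygen and is expelled to an ortho-quinone methide, and a second hydride completes the deoxygenation. The fallback comes back to the route at 10; step 3 is then not needed.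

**Step 12.** The enolate is delocalised into the furan ester and the new bond joins a furan-bearing carbon to a fully substituted allyl terminus. The [3,3] shift may therefore be slow, leaving time for ionisation of the allylic C–O bond and recombination at the primary terminus, or for hydrolytic return to 19. The fallback forms the same bond with an electrophile that can only react at its tertiary carbon. It sets out from acid 17. A Dakin–West-type reaction (Ac2O, N-methylimidazole) with loss of CO2 gives methyl 5-ArB-2-(2-oxopropyl)furan-3-carboxylate F10. Me3SiOTf and Et3N enolise toward the furan to methyl 5-ArB-2-[2-(trimethylsilyloxy)prop-1-enyl]furan-3-carboxylate F11. Nicholas alkylation with the Co2(CO)6 complex of 2-methylbut-3-yn-2-ol F12 (from the alkynol and Co2(CO)8) and BF3·OEt2 at −78 °C gives the Co2(CO)6 complex of methyl 5-ArB-2-(4,4-dimethyl-2-oxohex-5-yn-3-yl)furan-3-carboxylate F13. Me3NO releases methyl 5-ArB-2-(4,4-dimethyl-2-oxohex-5-yn-3-yl)furan-3-carboxylate F14. Semi-hydrogenation over Pd/CaCO3 poisoned with Pb(OAc)2 and quinoline reduces only the terminal alkyne. The fallback comes back to the route at 24; steps 11–13 are then not needed.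

## Further compounds

F1 | step 14 | allyl 4-[5-ArB-3-(methoxycarbonyl)furan-2-yl]-5,5-dimethyl-3-oxohept-6-enoate (racemic) | C=CCOC(=O)CC(=O)C(C(C)(C)C=C)c1oc(-c2c(CC=C(C)C)c(O[Si](C(C)C)(C(C)C)C(C)C)cc3c2CCC(C)(C)O3)cc1C(=O)OC
F2 | step 14 | allyl 2-ArB-4,6-dihydroxy-7-(2-methylbut-3-en-2-yl)benzofuran-5-carboxylate | C=CCOC(=O)c1c(O)c(C(C)(C)C=C)c2oc(-c3c(CC=C(C)C)c(O[Si](C(C)C)(C(C)C)C(C)C)cc4c3CCC(C)(C)O4)cc2c1O
F3 | step 14 | 2-ArB-4,6-dihydroxy-7-(2-methylbut-3-en-2-yl)benzofuran-5-carboxylic acid | OC(=O)c1c(O)c(C(C)(C)C=C)c2oc(-c3c(CC=C(C)C)c(O[Si](C(C)C)(C(C)C)C(C)C)cc4c3CCC(C)(C)O4)cc2c1O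
F4 | step 4 | 5,7-dihydroxy-2,2-dimethylchroman-4-one | CC1(C)CC(=O)c2c(O)cc(O)cc2O1
F5 | step 4 | 5-hydroxy-2,2-dimethyl-7-(triisopropylsilyloxy)chroman-4-one | CC1(C)CC(=O)c2c(O)cc(O[Si](C(C)C)(C(C)C)C(C)C)cc2O1
F6 | step 4 | ethyl 2,2-dimethyl-4-oxo-7-(triisopropylsilyloxy)chroman-5-yl carbonate | CCOC(=O)Oc1cc(O[Si](C(C)C)(C(C)C)C(C)C)cc2c1C(=O)CC(C)(C)O2
F7 | step 9 | 5-(1-ethoxyvinyl)-2,2-dimethyl-6-(3-methylbut-2-enyl)-7-(triisopropylsilyloxy)chroman | C=C(OCC)c1c(CC=C(C)C)c(O[Si](C(C)C)(C(C)C)C(C)C)cc2c1CCC(C)(C)O2
F8 | step 9 | 2-bromo-1-ArB-ethanone | O=C(CBr)c1c(CC=C(C)C)c(O[Si](C(C)C)(C(C)C)C(C)C)cc2c1CCC(C)(C)O2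
F9 | step 9 | dimethyl 2-(2-ArB-2-oxoethyl)-3-oxopentanedioate (racemic) | COC(=O)CC(=O)C(CC(=O)c1c(CC=C(C)C)c(O[Si](C(C)C)(C(C)C)C(C)C)cc2c1CCC(C)(C)O2)C(=O)OC
F10 | step 12 | methyl 5-ArB-2-(2-oxopropyl)furan-3-carboxylate | CC(=O)Cc1oc(-c2c(CC=C(C)C)c(O[Si](C(C)C)(C(C)C)C(C)C)cc3c2CCC(C)(C)O3)cc1C(=O)OC
F11 | step 12 | methyl 5-ArB-2-[2-(trimethylsilyloxy)prop-1-enyl]furan-3-carboxylate | CC(O[Si](C)(C)C)=Cc1oc(-c2c(CC=C(C)C)c(O[Si](C(C)C)(C(C)C)C(C)C)cc3c2CCC(C)(C)O3)cc1C(=O)OC
F12 | step 12 | Co2(CO)6 complex of 2-methylbut-3-yn-2-ol | CC(C)(O)C12[CH]3[Co]1(=C=O)(=C=O)(=C=O)[Co]23(=C=O)(=C=O)=C=O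
F13 | step 12 | Co2(CO)6 complex of methyl 5-ArB-2-(4,4-dimethyl-2-oxohex-5-yn-3-yl)furan-3-carboxylate (racemic) | CC(=O)C(c1oc(-c2c(CC=C(C)C)c(O[Si](C(C)C)(C(C)C)C(C)C)cc3c2CCC(C)(C)O3)cc1C(=O)OC)C(C)(C)C12[CH]3[Co]1(=C=O)(=C=O)(=C=O)[Co]23(=C=O)(=C=O)=C=O
F14 | step 12 | methyl 5-ArB-2-(4,4-dimethyl-2-oxohex-5-yn-3-yl)furan-3-carboxylate (racemic) | C#CC(C)(C)C(C(C)=O)c1oc(-c2c(CC=C(C)C)c(O[Si](C(C)C)(C(C)C)C(C)C)cc3c2CCC(C)(C)O3)cc1C(=O)OC
A1 | alternative 1 | methyl 4-[4,6-bis(tert-butyldimethylsilyloxy)-7-(2-methylbut-3-en-2-yl)benzofuran-2-yl]-2,6-bis(2-methylbut-3-en-2-yloxy)benzoate | COC(=O)c1c(OC(C)(C)C=C)cc(-c2cc3c(O[Si](C)(C)C(C)(C)C)cc(O[Si](C)(C)C(C)(C)C)c(C(C)(C)C=C)c3o2)cc1OC(C)(C)C=C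
A2 | alternative 1 | methyl 4-[4,6-bis(tert-butyldimethylsilyloxy)-7-(2-methylbut-3-en-2-yl)benzofuran-2-yl]-2,6-dihydroxy-3,5-bis(3-methylbut-2-enyl)benzoate | COC(=O)c1c(O)c(CC=C(C)C)c(-c2cc3c(O[Si](C)(C)C(C)(C)C)cc(O[Si](C)(C)C(C)(C)C)c(C(C)(C)C=C)c3o2)c(CC=C(C)C)c1O
A3 | alternative 2 | methyl 3-[3,5-bis(tert-butyldimethylsilyloxy)-2-(2-methylbut-3-en-2-yl)phenoxy]-3-[7-(tert-butyldimethylsilyloxy)-2,2-dimethyl-6-(3-methylbut-2-enyl)chroman-5-yl]acrylate | COC(=O)C=C(Oc1cc(O[Si](C)(C)C(C)(C)C)cc(O[Si](C)(C)C(C)(C)C)c1C(C)(C)C=C)c1c(CC=C(C)C)c(O[Si](C)(C)C(C)(C)C)cc2c1CCC(C)(C)O2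
A4 | alternative 2 | methyl 4,6-bis(tert-butyldimethylsilyloxy)-2-[7-(tert-butyldimethylsilyloxy)-2,2-dimethyl-6-(3-methylbut-2-enyl)chroman-5-yl]-7-(2-methylbut-3-en-2-yl)benzofuran-3-carboxylate | COC(=O)c1c(-c2c(CC=C(C)C)c(O[Si](C)(C)C(C)(C)C)cc3c2CCC(C)(C)O3)oc2c(C(C)(C)C=C)c(O[Si](C)(C)C(C)(C)C)cc(O[Si](C)(C)C(C)(C)C)c12
A5 | alternative 3 | 1-methoxy-7-methyl-1,3-bis(trimethylsilyloxy)octa-1,3,6-triene | COC(O[Si](C)(C)C)=CC(O[Si](C)(C)C)=CCC=C(C)C
A6 | alternative 3 | 1-[4,6-bis(tert-butyldimethylsilyloxy)-7-(2-methylbut-3-en-2-yl)benzofuran-2-yl]-5-methylhex-4-en-1-yn-3-one | CC(C)=CC(=O)C#Cc1cc2c(O[Si](C)(C)C(C)(C)C)cc(O[Si](C)(C)C(C)(C)C)c(C(C)(C)C=C)c2o1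
A7 | alternative 3 | 1-{2-[4,6-bis(tert-butyldimethylsilyloxy)-7-(2-methylbut-3-en-2-yl)benzofuran-2-yl]-4,6-dihydroxy-3-(3-methylbut-2-enyl)phenyl}-3-methylbut-2-en-1-one | C=CC(C)(C)c1c(O[Si](C)(C)C(C)(C)C)cc(O[Si](C)(C)C(C)(C)C)c2cc(-c3c(CC=C(C)C)c(O)cc(O)c3C(=O)C=C(C)C)oc12
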